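Ring A (C5–C6–C7–C8–C9–C10–C1) is cut back by one carbon. C7 is a lone CH between the oxygen-bearing C6 and the methyl-bearing C8, so its removal leaves a six-membered trans-fused hydrindanone with the C6 carbonyl. The key step puts C7 back in one operation: methylene transfer to the C6=C8 silyl enol ether, then FeCl3 opening of the siloxycyclopropane and loss of HCl form the C6–C7 and C7–C8 bonds and deliver ring A as the 8-methyl-7-en-6-one. Its precursor is the 8-methyl hydrindanone as its C6=C8 trimethylsilyl enol ether, with C4 as a triethylsilyl-protected isopropyl carbinol and the 1β-methyl, 4β-oxygen and 5α-hydrogen centres already set.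

Key step: step 11

Remarks
- Numbering: daucane locants are used for all bicyclic compounds (ring B = C1(CH3)–C2–C3–C4–C5; the six- or seven-membered ring = C5–C6–(C7)–C8–C9–C10–C1); β is the face of the C1 methyl group.
- The target SMILES is read as the trans-fused daucane with 1β-methyl, 4β-hydroxyl, 5α-hydrogen and 6α-acyloxy, (1R,4R,5S,6S) in daucane numbering.
- Design choice: the C4 silyl ether is triethylsilyl, not trimethylsilyl, because it must survive hydroboration, enolate chemistry, FeCl3 and methanolic acetate.
- Assumption: C8 of the methylated ketone and the two ring-fusion carbons of the siloxycyclopropane form as epimer mixtures; all become sp2 in the key step and are left undefined in the SMILES.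
- Stereocontrol: C1 by the catalyst (step 2), C4 by addition anti to the C1 methyl (step 5), C5 by hydroboration (step 7), C6 by hydroxyl-directed hydride delivery (step 14).

Step 1
Reactants: 1 3-ethoxycyclopent-2-en-1-one; 2 5-bromopent-1-ene
Product: 5 3-(pent-4-en-1-yl)cyclopent-2-en-1-one, via pent-4-enylmagnesium bromide 3 (not isolated), via bromomagnesium 3-ethoxy-1-(pent-4-enyl)cyclopent-2-en-1-olate 4 (not isolated)
Conditions: Mg, THF, rt; then 1, THF, 0 °C; then 1 M HCl, 0 °C to rt
Reagents that add atoms: none
Why: Stork–Danheiser sequence, in which the Grignard reagent adds 1,2 to the vinylogous ester and acid hydrolysis of the enol ether with loss of water transposes the carbonyl to give the 3-alkyl enone; no stereocentre is formed.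

Step 2
Reactants: 5 3-(pent-4-en-1-yl)cyclopent-2-en-1-one; 6 trimethylaluminium
Product: 7 (S)-3-methyl-3-(pent-4-en-1-yl)cyclopentan-1-one
Conditions: Me3Al, Cu(OTf)2 (5 mol %), chiral sulfonate-bearing N-heterocyclic carbene ligand (5 mol %), THF, −78 °C; 1 M HCl work-up
Reagents that add atoms: none
Why: Copper-catalysed asymmetric conjugate addition of Me3Al to a β-alkyl cyclopentenone is a known route to all-carbon quaternary centres in five-membered rings, and the ligand enantiomer is chosen so that methyl adds to the enone face that makes C1 (S), the only stereocentre carried forward.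

Step 3
Reactants: 7 (S)-3-methyl-3-(pent-4-en-1-yl)cyclopentan-1-one
Product: 9 (S)-4-(1-methyl-3-oxocyclopentyl)butanal, via ozonide 8 (not isolated)
Conditions: O3, CH2Cl2, −78 °C; then Me2S, −78 °C to rt
Reagents that add atoms: ozone, [O-][O+]=O
Why: Ozonolysis with reductive work-up cleaves only the terminal alkene to the aldehyde, the ketone and the C1 quaternary centre being inert to ozone.

Step 4
Reactants: 9 (S)-4-(1-methyl-3-oxocyclopentyl)butanal
Product: 10 (S)-7a-methyl-1,2,5,6,7,7a-hexahydro-3H-inden-3-one
Conditions: KOH, MeOH, 0 to 50 °C (dilute)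
Reagents that add atoms: none
Why: Intramolecular aldol condensation, in which the cyclopentanone enolate on the C5 side adds to the aldehyde in a 6-(enolexo)-exo-trig closure and dehydrates to the conjugated C5=C6 enone, whereas the competing aldol of the aldehyde enolate onto the ketone gives a bridged ketol that cannot dehydrate and reverts; C5 is deliberately planar here, so C1 stays the only stereocentre.

Step 5
Reactants: 10 (S)-7a-methyl-1,2,5,6,7,7a-hexahydro-3H-inden-3-one; 11 isopropylmagnesium chloride
Product: 12 (3R,7aS)-7a-methyl-3-(propan-2-yl)-2,3,5,6,7,7a-hexahydro-1H-inden-3-ol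
Conditions: i-PrMgCl, CeCl3, THF, −78 °C; aq. NH4Cl
Reagents that add atoms: none
Why: Organocerium 1,2-addition (suppresses enolisation, reduction and conjugate addition), in which the C1 methyl stands perpendicular over the β-face of the planar enone so that isopropyl enters C4 from the α-face and the carbinol has 4β-OH (cis to the C1 methyl), a control that closing ring B by aldol onto a cyclohexanone enolate would not give because that closure is expected to be cis-fused with isopropyl syn to the methyl.

Step 6
Reactants: 12 (3R,7aS)-7a-methyl-3-(propan-2-yl)-2,3,5,6,7,7a-hexahydro-1H-inden-3-ol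
Product: 13 (3R,7aS)-7a-methyl-3-(propan-2-yl)-3-(triethylsilyloxy)-2,3,5,6,7,7a-hexahydro-1H-indene
Conditions: Et3SiOTf, 2,6-lutidine, CH2Cl2, −78 to 0 °C
Reagents that add atoms: triethylsilyl trifluoromethanesulfonate, CC[Si](CC)(CC)OS(=O)(=O)C(F)(F)F
Why: Silyl triflate silylation of the hindered tertiary allylic alcohol under non-acidic conditions gives an ether that blocks retro-aldol and dehydration at every later C6-ketone stage.

Step 7
Reactants: 13 (3R,7aS)-7a-methyl-3-(propan-2-yl)-3-(triethylsilyloxy)-2,3,5,6,7,7a-hexahydro-1H-indene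
Product: 15 trans-fused 7a-methyl-3-(propan-2-yl)-3-(triethylsilyloxy)octahydro-1H-inden-4-ol (1β-methyl 4β-OSiEt3 5α-H 6α-OH), via C6 alkylborane 14 (not isolated)
Conditions: BH3·THF, THF, 0 °C to rt; then NaOH, H2O2, H2O, 0 °C to rt
Reagents that add atoms: hydrogen peroxide, OO
Why: Hydroboration–oxidation, in which boron goes to the less substituted C6 and hydrogen to C5 in a syn addition expected from the α-face, opposite to the perpendicular C1 methyl and the C4 silyloxy group, setting 5α-H (trans ring fusion) and 6α-OH, the C–B bond being oxidised with retention.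

Step 8
Reactants: 15 trans-fused 7a-methyl-3-(propan-2-yl)-3-(triethylsilyloxy)octahydro-1H-inden-4-ol
Product: 16 trans-fused 7a-methyl-3-(propan-2-yl)-3-(triethylsilyloxy)octahydro-4H-inden-4-one (C6 ketone; 1β-methyl 4β-OSiEt3 5α-H)
Conditions: Dess–Martin periodinane, pyridine, CH2Cl2, rt
Reagents that add atoms: none
Why: Dess–Martin oxidation of the secondary alcohol gives the C6 ketone, and C5, though now epimerisable, should stay trans because the cis-fused epimer would push the C4 isopropyl group onto the concave face against the carbonyl, so a minor 5β-epimer from step 7 could be equilibrated here.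

Step 9
Reactants: 16 trans-fused 7a-methyl-3-(propan-2-yl)-3-(triethylsilyloxy)octahydro-4H-inden-4-one; 17 iodomethane
Product: 19 5,7a-dimethyl-3-(propan-2-yl)-3-(triethylsilyloxy)octahydro-4H-inden-4-one (8-methyl ketone; C8 epimers), via lithium C6=C8 enolate 18 (not isolated)
Conditions: LiN(i-Pr)2, THF, −78 °C; then MeI, −78 to −20 °C
Reagents that add atoms: none
Why: Kinetic enolate alkylation, in which the amide base removes a proton from the C8 methylene because C5–H is buried between the fully substituted C1 and C4, and MeI alkylates C8, whose configuration is irrelevant since it becomes sp2 in steps 10 and 11.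

Step 10
Reactants: 19 5,7a-dimethyl-3-(propan-2-yl)-3-(triethylsilyloxy)octahydro-4H-inden-4-one
Product: 20 C6=C8 trimethylsilyl enol ether of 19 (hydrindane bis-silyl derivative: C4 OSiEt3 and C6 OSiMe3)
Conditions: Me3SiOTf, Et3N, CH2Cl2, 0 °C to rt
Reagents that add atoms: trimethylsilyl trifluoromethanesulfonate, C[Si](C)(C)OS(=O)(=O)C(F)(F)F
Why: Soft enolisation with silyl triflate and amine, in which the only accessible α-hydrogen is at C8 and the tetrasubstituted C6=C8 enol ether is also the more stable isomer, so kinetic and thermodynamic control both give the required regiochemistry, the tertiary triethylsilyl ether being untouched.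

Step 11
Reactants: 20 C6=C8 trimethylsilyl enol ether; 21 diiodomethane
Product: 24 4β-(triethylsilyloxy)dauc-7-en-6-one, via siloxycyclopropane 22 (not isolated), via 8-chloro ketone 23 (not isolated)
Conditions: Et2Zn, CH2I2, CH2Cl2, 0 °C to rt; pyridine, filter, concentrate; then FeCl3, DMF, 0 °C to rt; then NaOAc, MeOH, reflux
Reagents that add atoms: none
Why: The zinc carbenoid EtZnCH2I transfers CH2 to the electron-rich C6=C8 enol ether in a concerted [2+1] addition, which closes the three-membered ring and forms the C6–C7 and C7–C8 bonds. FeCl3 then oxidises the siloxycyclopropane with loss of the trimethylsilyl group to an oxygen-centred radical at C6; β-scission of the internal C6–C8 bond gives the C6 ketone and a tertiary C8 radical in the enlarged ring, chlorine transfer from a second FeCl3 gives the 8-chloro ketone, and NaOAc removes HCl through the C7 enolate to give the conjugated 7-en-6-one. The closest known reaction types are the Simmons–Smith (Furukawa) cyclopropanation of silyl enol ethers and the FeCl3-mediated enlargement of 1-silyloxybicyclo[n.1.0]alkanes to 2-cycloalkenones one carbon larger. The seven-membered ring is therefore formed by fragmentation of the bicycle, not by a cyclisation, and no new stereocentre survives: both cyclopropane carbons become sp2, so the face of methylene transfer is immaterial and C1, C4 and C5 are not touched. The step needs cleavage of the internal and not an external cyclopropane bond, and elimination toward C7 and not C9 or the methyl; the first is secured by the tertiary radical at C8 (tertiary because of the methyl placed in step 9) and by relief of bicyclic strain, the second by the acidity of C7–H next to the carbonyl. The triethylsilyl ether keeps the C4 alcohol out of retro-aldol and ionisation under FeCl3 and methanolic acetate.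

Step 12
Reactants: 24 4β-(triethylsilyloxy)dauc-7-en-6-one
Product: 25 4β-(triethylsilyloxy)dauc-7-ene-6,9-dione
Conditions: Pd(OH)2/C (cat.), t-BuOOH, K2CO3, CH2Cl2, rt
Reagents that add atoms: tert-butyl hydroperoxide, CC(C)(C)OO
Why: γ-Oxidation of an α,β-enone to the 1,4-enedione, in which the tert-butylperoxyl radical abstracts hydrogen from the C9 methylene (secondary, preferred over the C8 methyl) and the γ-peroxide collapses to the ketone under K2CO3; no stereocentre is formed and the silyl ether protects C4–O from retro-aldol under the basic conditions.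

Step 13
Reactants: 25 4β-(triethylsilyloxy)dauc-7-ene-6,9-dione
Product: 26 4β-hydroxydauc-7-ene-6,9-dione
Conditions: HF·pyridine, THF, 0 °C to rt
Reagents that add atoms: none
Why: Cleavage of the tertiary triethylsilyl ether with a buffered HF source is non-basic, so the liberated tertiary β-hydroxy ketone is not exposed to retro-aldol opening of ring B, and the enedione is inert to fluoride.

Step 14
Reactants: 26 4β-hydroxydauc-7-ene-6,9-dione
Product: 27 4β,6α-dihydroxydauc-7-en-9-one
Conditions: Me4NBH(OAc)3, MeCN/AcOH, −30 to 0 °C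
Reagents that add atoms: none
Why: Evans–Saksena hydroxyl-directed reduction, in which the C4 hydroxyl exchanges onto boron and hydride is delivered internally to the β-face of the C6 carbonyl through a six-membered transition state, giving the 6α-alcohol (anti to 4β-OH), while the C9 enone carbonyl has no directing hydroxyl and is not reduced by the triacetoxyborohydride.

Step 15
Reactants: 28 p-coumaric acid
Product: 30 (E)-3-[4-(tert-butyldimethylsilyloxy)phenyl]prop-2-enoic acid, via bis-silylated coumarate 29 (not isolated)
Conditions: t-BuMe2SiCl, imidazole, DMF, rt; then AcOH, THF/H2O, rt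
Reagents that add atoms: tert-butyldimethylsilyl chloride, CC(C)(C)[Si](C)(C)Cl
Why: Exhaustive silylation of acid and phenol followed by selective hydrolysis of the far more labile silyl ester gives the phenol-protected acid with the E-alkene unchanged.

Step 16
Reactants: 27 4β,6α-dihydroxydauc-7-en-9-one; 30 (E)-3-[4-(tert-butyldimethylsilyloxy)phenyl]prop-2-enoic acid
Product: 32 4β-hydroxy-9-oxodauc-7-en-6α-yl (E)-3-[4-(tert-butyldimethylsilyloxy)phenyl]prop-2-enoate, via mixed anhydride 31 (not isolated)
Conditions: 2,4,6-Cl3C6H2COCl, Et3N, THF, rt; then 27, DMAP, toluene, rt to 40 °C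
Reagents that add atoms: none
Why: Yamaguchi esterification, in which DMAP attacks the less hindered cinnamoyl carbonyl of the mixed anhydride and acylates the secondary allylic C6 hydroxyl with retention, the tertiary C4 hydroxyl being too hindered to react.

Step 17
Reactants: 32 4β-hydroxy-9-oxodauc-7-en-6α-yl (E)-3-[4-(tert-butyldimethylsilyloxy)phenyl]prop-2-enoate
Product: 33 4β-hydroxy-9-oxodauc-7-en-6α-yl (E)-3-(4-hydroxyphenyl)prop-2-enoate (CNP0310968.1)
Conditions: Bu4NF, AcOH, THF, 0 °C
Reagents that add atoms: none
Why: Buffered fluoride cleaves the aryl silyl ether much faster than it attacks the ester, the enone or the tertiary alcohol, releasing the phenol of the target.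

Compound list
1 | 3-ethoxycyclopent-2-en-1-one | CCOC1=CC(=O)CC1 | starting material
2 | 5-bromopent-1-ene | C=CCCCBr | starting material
3 | pent-4-enylmagnesium bromide | C=CCCC[Mg]Br | intermediate (not isolated)
4 | bromomagnesium 3-ethoxy-1-(pent-4-enyl)cyclopent-2-en-1-olate (racemic) | CCOC1=CC(CCCC=C)(O[Mg]Br)CC1 | intermediate (not isolated)
5 | 3-(pent-4-en-1-yl)cyclopent-2-en-1-one | O=C1C=C(CCCC=C)CC1 | intermediate
6 | trimethylaluminium | C[Al](C)C | starting material
7 | (S)-3-methyl-3-(pent-4-en-1-yl)cyclopentan-1-one | O=C1C[C@@](C)(CCCC=C)CC1 | intermediate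
8 | ozonide of 7 (1,2,4-trioxolane, mixture at the trioxolane carbon) | O=C1C[C@@](C)(CCCC2OCOO2)CC1 | intermediate (not isolated)
9 | (S)-4-(1-methyl-3-oxocyclopentyl)butanal | O=C1C[C@@](C)(CCCC=O)CC1 | intermediate
10 | (S)-7a-methyl-1,2,5,6,7,7a-hexahydro-3H-inden-3-one (C4 ketone conjugated to C5=C6) | O=C1CC[C@]2(C)CCCC=C12 | intermediate
11 | isopropylmagnesium chloride | CC(C)[Mg]Cl | starting material
12 | (3R,7aS)-7a-methyl-3-(propan-2-yl)-2,3,5,6,7,7a-hexahydro-1H-inden-3-ol (4β-OH, cis to the C1 methyl) | C1=C2[C@](C)(CC[C@@]2(O)C(C)C)CCC1 | intermediate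
13 | (3R,7aS)-7a-methyl-3-(propan-2-yl)-3-(triethylsilyloxy)-2,3,5,6,7,7a-hexahydro-1H-indene | C1=C2[C@](C)(CC[C@@]2(O[Si](CC)(CC)CC)C(C)C)CCC1 | intermediate
14 | C6 alkylborane from 13 (6α-BH2, 5α-H) | C1[C@H](B)[C@@H]2[C@](C)(CC[C@@]2(O[Si](CC)(CC)CC)C(C)C)CC1 | intermediate (not isolated)
15 | trans-fused 7a-methyl-3-(propan-2-yl)-3-(triethylsilyloxy)octahydro-1H-inden-4-ol (1β-methyl, 4β-OSiEt3, 5α-H, 6α-OH) | C1[C@H](O)[C@@H]2[C@](C)(CC[C@@]2(O[Si](CC)(CC)CC)C(C)C)CC1 | intermediate
16 | trans-fused 7a-methyl-3-(propan-2-yl)-3-(triethylsilyloxy)octahydro-4H-inden-4-one (C6 ketone; 1β-methyl, 4β-OSiEt3, 5α-H) | C1C(=O)[C@@H]2[C@](C)(CC[C@@]2(O[Si](CC)(CC)CC)C(C)C)CC1 | intermediate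
17 | iodomethane | CI | starting material
18 | lithium C6=C8 enolate of 16 | C1=C(O[Li])[C@@H]2[C@](C)(CC[C@@]2(O[Si](CC)(CC)CC)C(C)C)CC1 | intermediate (not isolated)
19 | 5,7a-dimethyl-3-(propan-2-yl)-3-(triethylsilyloxy)octahydro-4H-inden-4-one (8-methyl ketone, C8 epimers) | CC1C(=O)[C@@H]2[C@](C)(CC[C@@]2(O[Si](CC)(CC)CC)C(C)C)CC1 | intermediate
20 | hydrindane bis-silyl derivative: C4 triethylsilyl ether and C6=C8 trimethylsilyl enol ether (8-methyl) | CC1=C(O[Si](C)(C)C)[C@@H]2[C@](C)(CC[C@@]2(O[Si](CC)(CC)CC)C(C)C)CC1 | intermediate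
21 | diiodomethane | ICI | starting material
22 | siloxycyclopropane: C7 methylene bridging C6 (OSiMe3) and C8 (CH3) of 20 | CC12CC1(O[Si](C)(C)C)[C@@H]1[C@](C)(CC[C@@]1(O[Si](CC)(CC)CC)C(C)C)CC2 | intermediate (not isolated)
23 | 8-chloro-4β-(triethylsilyloxy)daucan-6-one | CC1(Cl)CC(=O)[C@@H]2[C@](C)(CC[C@@]2(O[Si](CC)(CC)CC)C(C)C)CC1 | intermediate (not isolated)
24 | 4β-(triethylsilyloxy)dauc-7-en-6-one (5α-H, 1β-methyl) | CC1=CC(=O)[C@@H]2[C@](C)(CC[C@@]2(O[Si](CC)(CC)CC)C(C)C)CC1 | intermediate
25 | 4β-(triethylsilyloxy)dauc-7-ene-6,9-dione | CC1=CC(=O)[C@@H]2[C@](C)(CC[C@@]2(O[Si](CC)(CC)CC)C(C)C)CC1=O | intermediate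
26 | 4β-hydroxydauc-7-ene-6,9-dione | CC1=CC(=O)[C@@H]2[C@](C)(CC[C@@]2(O)C(C)C)CC1=O | intermediate
27 | 4β,6α-dihydroxydauc-7-en-9-one | CC1=C[C@H](O)[C@@H]2[C@](C)(CC[C@@]2(O)C(C)C)CC1=O | intermediate
28 | p-coumaric acid, (E)-3-(4-hydroxyphenyl)prop-2-enoic acid | OC(=O)/C=C/c1ccc(O)cc1 | starting material
29 | tert-butyldimethylsilyl (E)-3-[4-(tert-butyldimethylsilyloxy)phenyl]prop-2-enoate | CC(C)(C)[Si](C)(C)OC(=O)/C=C/c1ccc(O[Si](C)(C)C(C)(C)C)cc1 | intermediate (not isolated)
30 | (E)-3-[4-(tert-butyldimethylsilyloxy)phenyl]prop-2-enoic acid | OC(=O)/C=C/c1ccc(O[Si](C)(C)C(C)(C)C)cc1 | intermediate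
31 | mixed anhydride of 30 with 2,4,6-trichlorobenzoic acid | O=C(OC(=O)/C=C/c1ccc(O[Si](C)(C)C(C)(C)C)cc1)c1c(Cl)cc(Cl)cc1Cl | intermediate (not isolated)
32 | 4β-hydroxy-9-oxodauc-7-en-6α-yl (E)-3-[4-(tert-butyldimethylsilyloxy)phenyl]prop-2-enoate | CC1=C[C@H](OC(=O)/C=C/c2ccc(O[Si](C)(C)C(C)(C)C)cc2)[C@@H]2[C@](C)(CC[C@@]2(O)C(C)C)CC1=O | intermediate
33 | (1R,4R,5S,6S)-4-hydroxy-9-oxodauc-7-en-6-yl (E)-3-(4-hydroxyphenyl)prop-2-enoate, CNP0310968.1 | CC1=C[C@H](OC(=O)/C=C/c2ccc(O)cc2)[C@@H]2[C@](C)(CC[C@@]2(O)C(C)C)CC1=O | target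

Total step count: 17. Longest linear sequence: 16 steps (steps 1 to 14, then 16 and 17); step 15 is a one-step side branch.

Steps most likely to fail

Step 11. Methylene transfer to the tetrasubstituted enol ether, flanked by C5 and the C4 silyloxy group, may be slow, so that zinc iodide hydrolyses or isomerises the enol silane before the cyclopropane forms; in the iron step, premature loss of the C4 silyl group would expose the ketol to retro-aldol. The fallback delivers the extra carbon as dibromocarbene, a smaller and more electrophilic species, and enlarges the ring by the ionic cyclopropyl-to-allyl opening instead of the iron-mediated radical scission. It sets out from 20: CHBr3 and KOt-Bu in pentane at −20 °C give the 7,7-dibromo siloxycyclopropane F1. Warming in toluene opens the internal bond with loss of Me3SiBr to the 7-bromo-4β-(triethylsilyloxy)dauc-7-en-6-one F2. Bu3SnH with catalytic Pd(PPh3)4 removes the vinylic bromine, and the route is rejoined at 24.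

Step 12. Hydrogen abstraction at C9 is slowed by conjugation with the C6 carbonyl and by the neighbouring quaternary C1, so conversion may stall or the C8 methyl may be oxidised instead. The fallback postpones the C9 oxidation until C6 is an ester, so that the C–H bond to be oxidised is allylic to an isolated trisubstituted alkene. It sets out from 24: HF·pyridine gives 4β-hydroxydauc-7-en-6-one F3. Me4NBH(OAc)3 reduces C6 under the same hydroxyl direction to dauc-7-ene-4β,6α-diol F4. Yamaguchi acylation with 30 gives 4β-hydroxydauc-7-en-6α-yl (E)-3-[4-(tert-butyldimethylsilyloxy)phenyl]prop-2-enoate F5. Allylic oxidation of the C9 methylene with catalytic Rh2(cap)4 and t-BuOOH (or CrO3·3,5-dimethylpyrazole) installs the 9-ketone, and the route is rejoined at 32.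

Step 14. Exchange of the hindered tertiary C4 hydroxyl onto boron may be too slow, so that hydride is not delivered internally and C6 either stays unreduced or is attacked externally from the α-face to give the 6β-alcohol. The fallback ties the hydride to the C4 oxygen covalently before reduction. It sets out from 26: Me2SiHCl and imidazole silylate the tertiary hydroxyl to the 4β-(dimethylsilyloxy)dauc-7-ene-6,9-dione F6. SnCl4 at −78 °C (or catalytic Bu4NF) triggers intramolecular hydrosilylation of the C6 carbonyl from the β-face, a known anti-selective reduction of β-silyloxy ketones, giving the cyclic 4β,6α-O-dimethylsilylene derivative F7. HF·pyridine cleaves the silylene, and the route is rejoined at 27.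

Further compounds
F1 | step 11 | 7,7-dibromo siloxycyclopropane (dibromocarbene adduct of 20) | CC12C(Br)(Br)C1(O[Si](C)(C)C)[C@@H]1[C@](C)(CC[C@@]1(O[Si](CC)(CC)CC)C(C)C)CC2
F2 | step 11 | 7-bromo-4β-(triethylsilyloxy)dauc-7-en-6-one | CC1=C(Br)C(=O)[C@@H]2[C@](C)(CC[C@@]2(O[Si](CC)(CC)CC)C(C)C)CC1
F3 | step 12 | 4β-hydroxydauc-7-en-6-one | CC1=CC(=O)[C@@H]2[C@](C)(CC[C@@]2(O)C(C)C)CC1
F4 | step 12 | dauc-7-ene-4β,6α-diol | CC1=C[C@H](O)[C@@H]2[C@](C)(CC[C@@]2(O)C(C)C)CC1
F5 | step 12 | 4β-hydroxydauc-7-en-6α-yl (E)-3-[4-(tert-butyldimethylsilyloxy)phenyl]prop-2-enoate | CC1=C[C@H](OC(=O)/C=C/c2ccc(O[Si](C)(C)C(C)(C)C)cc2)[C@@H]2[C@](C)(CC[C@@]2(O)C(C)C)CC1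
F6 | step 14 | 4β-(dimethylsilyloxy)dauc-7-ene-6,9-dione | CC1=CC(=O)[C@@H]2[C@](C)(CC[C@@]2(O[SiH](C)C)C(C)C)CC1=O
F7 | step 14 | 4β,6α-O-(dimethylsilylene)-4,6-dihydroxydauc-7-en-9-one | CC1=C[C@H](O3)[C@@H]2[C@](C)(CC[C@@]2(O[Si]3(C)C)C(C)C)CC1=O
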